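**Retrosynthetic overview**
- Prenyl ether O–CH2 bond: mono-O-alkylation of the symmetric ring A diol 1 (bought) with prenyl bromide 2 gives phenol 3.
- Key disconnection, the diaryl ether C–O bond: Cu-catalysed Ullmann coupling of 3 with the ring B bromo-aldehyde 4 (bought) gives aldehyde 5. The ortho CHO activates the bromide.
- CH2OH from CHO: chemoselective NaBH4 reduction of 5 gives target 6.
- No ring is formed at any point; both benzene rings are bought ready-made and the route is convergent.

Assumption: the target has no stereocentre and no stereogenic double bond (the alkene carries two methyl groups), so it is achiral and the "single enantiomer" is the compound itself. Compounds 1, 2 and 4 are taken as catalogue chemicals.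

**Route**

Step 1
Reactants: 1 methyl 2,6-dihydroxy-4-methylbenzoate; 2 prenyl bromide (1-bromo-3-methylbut-2-ene)
Product: 3 methyl 2-hydroxy-4-methyl-6-[(3-methylbut-2-en-1-yl)oxy]benzoate
Conditions: 2 (1.05 equiv), K2CO3 (1.1 equiv), acetone, reflux, 8 h
Reagents that add atoms: prenyl bromide (compound 2), CC(C)=CCBr
Why: Williamson ether synthesis (SN2 on the primary allylic bromide) stops after one alkylation because the remaining OH is locked in a hydrogen bond to the ester carbonyl and reacts much more slowly; no stereocentre is formed.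

Step 2
Reactants: 3 methyl 2-hydroxy-4-methyl-6-[(3-methylbut-2-en-1-yl)oxy]benzoate; 4 2-bromo-3,5-dimethoxybenzaldehyde
Product: 5 methyl 2-(2-formyl-4,6-dimethoxyphenoxy)-4-methyl-6-[(3-methylbut-2-en-1-yl)oxy]benzoate
Conditions: CuI (10 mol %), picolinic acid (20 mol %), K3PO4 (2 equiv), DMSO, 90 °C, Ar, 24 h
Reagents that add atoms: none
Why: Ullmann diaryl ether synthesis, in which the ortho-formyl group activates the C–Br bond toward monovalent copper and the picolinate ligand tolerates ortho-substituted partners, while the methyl ester, prenyl ether and aldehyde are inert at 90 °C; no stereocentre is formed.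

Step 3
Reactants: 5 methyl 2-(2-formyl-4,6-dimethoxyphenoxy)-4-methyl-6-[(3-methylbut-2-en-1-yl)oxy]benzoate
Product: 6 methyl 2-[2-(hydroxymethyl)-4,6-dimethoxyphenoxy]-4-methyl-6-[(3-methylbut-2-en-1-yl)oxy]benzoate
Conditions: NaBH4, MeOH/THF 4:1, 0 °C, 30 min; aq. NH4Cl
Reagents that add atoms: none
Why: Chemoselective borohydride reduction, since NaBH4 at 0 °C reduces the aryl aldehyde within minutes but leaves the hindered methyl benzoate, the aryl ethers and the trisubstituted alkene untouched; no stereocentre is formed.

**Compound list**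
1 | methyl 2,6-dihydroxy-4-methylbenzoate | COC(=O)c1c(O)cc(C)cc1O | starting material
2 | prenyl bromide (1-bromo-3-methylbut-2-ene) | CC(C)=CCBr | starting material
3 | methyl 2-hydroxy-4-methyl-6-[(3-methylbut-2-en-1-yl)oxy]benzoate | COC(=O)c1c(O)cc(C)cc1OCC=C(C)C | intermediate
4 | 2-bromo-3,5-dimethoxybenzaldehyde | COc1cc(OC)c(Br)c(C=O)c1 | starting material
5 | methyl 2-(2-formyl-4,6-dimethoxyphenoxy)-4-methyl-6-[(3-methylbut-2-en-1-yl)oxy]benzoate | COC(=O)c1c(OCC=C(C)C)cc(C)cc1Oc1c(C=O)cc(OC)cc1OC | intermediate
6 | methyl 2-[2-(hydroxymethyl)-4,6-dimethoxyphenoxy]-4-methyl-6-[(3-methylbut-2-en-1-yl)oxy]benzoate | COC(=O)c1c(OCC=C(C)C)cc(C)cc1Oc1c(CO)cc(OC)cc1OC | target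

**Totals**
Total step count: 3. Longest linear sequence: 3 steps (1 → 3 → 5 → 6).

**Steps most likely to fail, with fallbacks**

Step 2 is the most likely to fail. The phenol of 3 is hindered and hydrogen-bonded to its ester, and the bromide of 4 sits between CHO and OMe, so conversion may stall or 4 may be debrominated. The fallback is a carboxylate-assisted (Hurtley-type) Ullmann coupling at the acid oxidation level, followed by chemoselective reduction of the acid. It sets out from 4, which a Pinnick oxidation (NaClO2, NaH2PO4, 2-methylbut-2-ene, t-BuOH/H2O, 25 °C) turns into 2-bromo-3,5-dimethoxybenzoic acid F1. The potassium carboxylate holds copper next to the C–Br bond and is coupled with phenol 3 (Cu powder, Cu2O, K2CO3, DMF, 110 °C) to give 2-{2-(methoxycarbonyl)-5-methyl-3-[(3-methylbut-2-en-1-yl)oxy]phenoxy}-3,5-dimethoxybenzoic acid F2. CDI in THF at 25 °C converts the free acid into methyl 2-[2-(1H-imidazol-1-ylcarbonyl)-4,6-dimethoxyphenoxy]-4-methyl-6-[(3-methylbut-2-en-1-yl)oxy]benzoate F3 (the acyl imidazolide, not isolated). NaBH4 in THF/H2O at 0 °C reduces only this activated acyl group and leaves the methyl ester, so the fallback comes back to the route at 6 and step 3 is no longer needed.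

Step 1 is second. Mono-alkylation of a symmetric diol can give a mixture of diol, mono-ether and bis-ether, with some C-prenylation. The fallback reverses the order so that no selective alkylation is needed. It sets out from 1, used in 2.5-fold excess in the Cu-catalysed coupling with 4 (CuI, picolinic acid, K3PO4, DMSO, 90 °C), to give methyl 2-(2-formyl-4,6-dimethoxyphenoxy)-6-hydroxy-4-methylbenzoate F4; the excess diol is recovered by chromatography. This compound has a single phenol, which is alkylated with prenyl bromide 2 (K2CO3, DMF, 25 °C) with no possibility of over-alkylation, and the fallback comes back to the route at 5.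

Step 3 is the least risky. The only plausible problem is that the benzylic alkoxide formed under basic borohydride conditions attacks the methyl ester on the neighbouring ring (ester exchange or the eight-membered lactone). The fallback replaces ionic hydride reduction by a neutral catalytic hydrosilylation in which the oxygen is silylated as it forms and is never a free alkoxide. It sets out from 5: [(Ph3P)CuH]6 (2 mol %) and PhMe2SiH (1.2 equiv) in toluene at 25 °C add Si–H across the C=O to give methyl 2-[2-({[dimethyl(phenyl)silyl]oxy}methyl)-4,6-dimethoxyphenoxy]-4-methyl-6-[(3-methylbut-2-en-1-yl)oxy]benzoate F5. AcOH/THF/H2O (3:1:1, 25 °C) then cleaves the labile silyl ether without touching the prenyl ether or the ester, and the fallback comes back to the route at 6.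

**Further compounds**
F1 | step 2 | 2-bromo-3,5-dimethoxybenzoic acid | COc1cc(OC)c(Br)c(C(=O)O)c1
F2 | step 2 | 2-{2-(methoxycarbonyl)-5-methyl-3-[(3-methylbut-2-en-1-yl)oxy]phenoxy}-3,5-dimethoxybenzoic acid | COC(=O)c1c(OCC=C(C)C)cc(C)cc1Oc1c(C(=O)O)cc(OC)cc1OC
F3 | step 2 | methyl 2-[2-(1H-imidazol-1-ylcarbonyl)-4,6-dimethoxyphenoxy]-4-methyl-6-[(3-methylbut-2-en-1-yl)oxy]benzoate | COC(=O)c1c(OCC=C(C)C)cc(C)cc1Oc1c(C(=O)n2ccnc2)cc(OC)cc1OC
F4 | step 1 | methyl 2-(2-formyl-4,6-dimethoxyphenoxy)-6-hydroxy-4-methylbenzoate | COC(=O)c1c(O)cc(C)cc1Oc1c(C=O)cc(OC)cc1OC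
F5 | step 3 | methyl 2-[2-({[dimethyl(phenyl)silyl]oxy}methyl)-4,6-dimethoxyphenoxy]-4-methyl-6-[(3-methylbut-2-en-1-yl)oxy]benzoate | COC(=O)c1c(OCC=C(C)C)cc(C)cc1Oc1c(CO[Si](C)(C)c2ccccc2)cc(OC)cc1OC
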